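By 4.00 h target has stopped rising in both earlier runs, whose charges differ in free catalyst.

| setting | epsilon | eta | Friday's | Monday's |
|---|---|---|---|---|
| starting material | 0.78 M | 0.78 M | 0.78 M | 0.78 M |
| reagent | 1.56 M | 1.56 M | 1.56 M | 1.56 M |
| second substrate | 0.39 M | 0.39 M | 0.390 M | 0.390 M |
| free catalyst | 48 mM | 69 mM | 39 mM | 58 mM |
| remark | run made earlier | run made earlier |  |  |
| time |  |  | 5.0 h | 5.0 h |

- epsilon (time / h: target / %): 0.333: 16.7; 0.833: 26.7; 1.50: 30.8; 2.50: 29.5; 4.00: 30.3
- eta (time / h: target / %): 0.250: 20.6; 0.500: 31.2; 1.00: 35.8; 2.00: 38.1; 4.00: 38.6

(standard deviation of a reading: 1 percentage point)

- a species is counted by the starting material in it: one side product counts as two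

1. which of the two there is more of at the end, counted by the starting material in each, Friday's (side product / target)
2. which of the two there is more of at the end, counted by the starting material in each, Monday's (side product / target)
3. how much target is there at the end, in percent of the starting material charged: Friday's
4. how much target is there at the end, in percent of the starting material charged: Monday's

We turn the question round: what would have to be true for target to end above side product? Between the last two readings target moves 0.8 percentage points in the epsilon run and 0.5 points in the eta run, against a scatter of 1 point, so we read the last values as plateaus and assume that the starting material is gone by then. Suppose that it leaves by two first-order routes, one to target at a rate proportional to [free catalyst] and one to side product at a rate independent of it. Each bit lost then splits in a fixed ratio, and integrating over full conversion gives a target share of [free catalyst]/([free catalyst] + K).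

Solving for K, the epsilon run gives 110 mM and the eta run 110 mM. These are two separate flasks, so their agreement is a check on the form. We carry their mean, 110 mM, as the crossover level, the [free catalyst] at which target and side product take equal shares at the charges of these two runs; it works as a selectivity factor.

On this reckoning, which holds for the 0.78 M of starting material charged in both runs, target ends ahead of side product above K. Friday's 39 mM and Monday's 58 mM both stand below it, Monday's by a factor of twice, so we expect side product to lead in both. Our reckoning gives 26.2% for Friday's and 34.5% for Monday's.

The forecast also names side product for Friday's and side product for Monday's, with 26.6% and 34.6% of target, close to our figures. It pictures “a catalysed route to target competing with a largely uncatalysed route to the dimeric side product”.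

Friday's flask ends with 27.1% target and 71.0% side product, Monday's with 35.1% and 64.4%.

    free catalyst → spent catalyst (k = 1.50 × 10⁻⁶ s⁻¹)
    starting material + target → side product (k = 5.10 × 10⁻⁴ M⁻¹ s⁻¹)
    second substrate + reagent + free catalyst → free catalyst + second product (k = 0.0460 M⁻² s⁻¹)
    starting material + reagent + free catalyst → free catalyst + target (k = 0.00400 M⁻² s⁻¹)

Read back from these ends, K is 105 mM for Friday's and 107 mM for Monday's. On a neighbouring flask, Friday's recipe with 0.023 M of free catalyst, K gives 17.3% target. That flask ends with 18.1% target and 74.7% side product, and 7.2% of its starting material is still there.

(The runs were generated by integration on assumed constants; the scatter is artificial.)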